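## Retrosynthetic overview

- Acredinone A is a 2,3-diarylinden-1-one. Its five-membered ring (C1, C2, C3, C3a, C7a) is opened last, by retro carbonyl–alkyne metathesis, to a C2-symmetric tolane in which C1≡C2 is an alkyne and C3 is a diaryl ketone carbon.
- The plan rests on one feature: ring A (C3a to C7a) and ring B (C1' to C6') are the same pentasubstituted 4-methoxyphenol. OH (C4, C3') sits ortho to the aroyl-bearing carbon (C3a, C2') and OMe (C7, C6') ortho to the carbon carrying C1 or C2 (C7a, C1'). This is the retron of a 1-methoxy-1-siloxydiene/ynone Diels–Alder aromatisation.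
- Both arenes are cut at C7–C7a/C3a–C4 and C1'–C6'/C2'–C3', leading back to an open-chain 1,8-diaryl-octa-2,4,6-triyne-1,8-dione and two molecules of a 1,4-dimethoxy-3-methyl-1-siloxybutadiene.
- The triyne dione comes from 2,6-dimethoxybenzaldehyde by ethynyl and butadiynyl additions, Cadiot–Chodkiewicz coupling and MnO2 oxidation. The diene comes from a (Z)-4-methoxy-3-methylbut-2-enoate made by syn-carbocupration of an ynoate, which fixes both the site of γ-deprotonation and the enol ether geometry.
- Ring order: rings A and B together in one operation (step 10), then the indenone five-membered ring (step 11).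

Key step: step 10

Remark: the carbinol intermediates are racemic or diastereomer mixtures, their stereocentres are removed by oxidation before the key step, and the target has no stereocentre. The C1 geometry of the diene does not affect the outcome; its C3=C4 geometry (methoxy trans to C2) does.

## Route

Step 1
Reactants: 1 2,6-dimethoxybenzaldehyde; 2 ethynylmagnesium bromide
Product: 3 1-(2,6-dimethoxyphenyl)prop-2-yn-1-ol (racemic)
Conditions: THF, 0 °C to rt; then aq. NH4Cl
Reagents that add atoms: none
Why: 1,2-addition of an alkynyl Grignard reagent to a non-enolisable aryl aldehyde is reliable even between two ortho methoxy groups, and the racemic carbinol centre is removed by oxidation in step 6.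

Step 2
Reactants: 3 1-(2,6-dimethoxyphenyl)prop-2-yn-1-ol
Product: 4 3-bromo-1-(2,6-dimethoxyphenyl)prop-2-yn-1-ol (racemic)
Conditions: NBS (1.1 equiv), AgNO3 (cat.), acetone, rt, dark
Reagents that add atoms: N-bromosuccinimide, O=C1CCC(=O)N1Br
Why: silver-catalysed bromination of a terminal alkyne through its silver acetylide should be much faster than ring bromination of the dimethoxyarene and leaves the carbinol untouched.

Step 3
Reactants: 5 1,4-bis(trimethylsilyl)buta-1,3-diyne; 1 2,6-dimethoxybenzaldehyde
Product: 7 1-(2,6-dimethoxyphenyl)-5-(trimethylsilyl)penta-2,4-diyn-1-ol (racemic), via lithium (trimethylsilyl)butadiynide 6 (not isolated)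
Conditions: MeLi·LiBr (1.0 equiv), THF, rt; then 1, −78 °C to 0 °C; then aq. NH4Cl
Reagents that add atoms: none
Why: MeLi·LiBr cleaves one C–Si bond of the bis-silyl diyne selectively, and the resulting lithium butadiynide adds 1,2 to the aldehyde (acetylide addition) to give a racemic carbinol.

Step 4
Reactants: 7 1-(2,6-dimethoxyphenyl)-5-(trimethylsilyl)penta-2,4-diyn-1-ol
Product: 8 1-(2,6-dimethoxyphenyl)penta-2,4-diyn-1-ol (racemic)
Conditions: K2CO3 (cat.), MeOH/THF, 0 °C; used at once
Reagents that add atoms: none
Why: carbonate-catalysed methanolysis of an alkynyl C–Si bond is a standard protodesilylation that the free carbinol and the aryl ethers tolerate.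

Step 5
Reactants: 4 3-bromo-1-(2,6-dimethoxyphenyl)prop-2-yn-1-ol; 8 1-(2,6-dimethoxyphenyl)penta-2,4-diyn-1-ol
Product: 9 1,8-bis(2,6-dimethoxyphenyl)octa-2,4,6-triyne-1,8-diol (mixture of meso and racemic diastereomers)
Conditions: CuCl (cat.), NH2OH·HCl (cat.), n-BuNH2, MeOH/H2O, 0 °C, slow addition of 4
Reagents that add atoms: none
Why: Cadiot–Chodkiewicz coupling joins the copper acetylide of the terminal diyne to the 1-bromoalkyne under amine/hydroxylamine conditions that keep copper monovalent and tolerate free propargylic alcohols; the diastereomer mixture is of no consequence.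

Step 6
Reactants: 9 1,8-bis(2,6-dimethoxyphenyl)octa-2,4,6-triyne-1,8-diol
Product: 10 1,8-bis(2,6-dimethoxyphenyl)octa-2,4,6-triyne-1,8-dione
Conditions: activated MnO2 (excess), CH2Cl2, rt, dark; filtration through Celite, used without storage
Reagents that add atoms: none
Why: both carbinols are benzylic and propargylic, the alcohol class that MnO2 oxidises under neutral heterogeneous conditions, and simple filtration spares the electrophilic triyne dione an aqueous work-up.

Step 7
Reactants: 11 3-methoxyprop-1-yne
Product: 13 methyl 4-methoxybut-2-ynoate, via lithium 3-methoxypropynide 12 (not isolated)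
Conditions: n-BuLi, THF, −78 °C; then ClCO2Me, −78 °C to 0 °C
Reagents that add atoms: methyl chloroformate, COC(=O)Cl
Why: acylation of a lithium acetylide with a chloroformate is a standard ynoate synthesis and the methyl ether is inert.

Step 8
Reactants: 13 methyl 4-methoxybut-2-ynoate
Product: 15 methyl (Z)-4-methoxy-3-methylbut-2-enoate, via alkenyl(methyl)cuprate 14 (not isolated)
Conditions: Me2CuLi (from CuI and 2 MeLi), THF, −78 °C; then MeOH, −78 °C
Reagents that add atoms: lithium dimethylcuprate (Me2CuLi), [Li+].C[Cu-]C
Why: syn-carbocupration (conjugate addition) of an ynoate at −78 °C followed by cold protonation retains the alkenylcopper geometry, so the new methyl group ends trans and the methoxymethyl group cis to the ester, fixing the (Z)-alkene.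

Step 9
Reactants: 15 methyl (Z)-4-methoxy-3-methylbut-2-enoate
Product: 17 (1Z,3E)-1,4-dimethoxy-3-methyl-1-(trimethylsilyloxy)buta-1,3-diene, via lithium dienolate 16 (not isolated)
Conditions: LiN(i-Pr)2, THF, −78 °C; then Me3SiCl, −78 °C to rt; pentane, filtration, distillation
Reagents that add atoms: chlorotrimethylsilane, C[Si](C)(C)Cl
Why: kinetic γ-deprotonation of a β,β-disubstituted enoate removes the proton from the γ-carbon cis to the ester (here CH2OMe, with the base bound to the s-cis carbonyl), allylic strain turns the methoxy group away from the ester (3E), and O-silylation of the dienolate gives the vinylogous silyl ketene acetal.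

Step 10
Reactants: 10 1,8-bis(2,6-dimethoxyphenyl)octa-2,4,6-triyne-1,8-dione; 17 (1Z,3E)-1,4-dimethoxy-3-methyl-1-(trimethylsilyloxy)buta-1,3-diene (3 equiv)
Product: 20 1,2-bis[2-(2,6-dimethoxybenzoyl)-3-hydroxy-6-methoxy-5-methylphenyl]ethyne, via bis-cycloadduct 18 (not isolated), via bis(aryl silyl ether) 19 (not isolated)
Conditions: toluene, 0 °C to 40 °C, argon, dark; then 1 M HCl, THF, rt
Reagents that add atoms: none
Why: Proposed new method: each outer triple bond of 10 is an ynone and should undergo an asynchronous normal-demand [4+2] cycloaddition with the vinylogous ketene acetal 17, in which the methoxy-bearing diene terminus (C4, the nucleophilic end) bonds first to the ynone β-carbon and the acetal carbon (C1) then closes onto the α-carbon, so that ring A (bonds C7–C7a and C3a–C4) and ring B (bonds C1'–C6' and C2'–C3') are each closed as six-membered carbocycles by a [4+2] mode. The closest known reaction type is the Diels–Alder addition/aromatisation of 1-alkoxy-1-siloxydienes with acetylenic ketones, which has not been shown twice on one conjugated triyne dione with the middle triple bond left intact. The 1,4-cyclohexadienes 18 should aromatise by 1,4-loss of methanol (OMe from the mixed acetal carbon, H from the CH(OMe) carbon) to the aryl silyl ethers 19, which dilute acid cleaves to the ketone-chelated phenols, so the four transient sp3 centres of 18 vanish and no stereocentre needs control. The regiochemistry needed (OH ortho to the aroyl carbon, OMe ortho to the alkyne carbon) is secured by the polarisation of each ynone by its own carbonyl group and by the two oxygen donors on C1 of 17, which make C4 the nucleophilic terminus. The site selectivity needed (outer triple bonds only) is secured by their direct conjugation to a carbonyl, whereas the inner triple bond is activated only vinylogously and, after the first annulation, lies between an electron-rich arene and an ynone; the 3E geometry of 17 allows the s-cis conformer that ring closure requires.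

Step 11
Reactants: 20 1,2-bis[2-(2,6-dimethoxybenzoyl)-3-hydroxy-6-methoxy-5-methylphenyl]ethyne
Product: 21 acredinone A
Conditions: TfOH (excess), CH2Cl2, 0 °C to rt
Reagents that add atoms: none
Why: Brønsted-acid-promoted intramolecular carbonyl–alkyne metathesis of an ortho-alkynyl diaryl ketone (formal [2+2]/retro-[2+2]) bonds the ketone carbon (C3) to the distal alkyne carbon (C2) and passes the oxygen to the proximal alkyne carbon (C1), closing the five-membered ring, and because 20 is C2-symmetric either ketone gives the same indenone with no stereocentre formed.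

## Compound list

1 | 2,6-dimethoxybenzaldehyde | COc1cccc(OC)c1C=O | starting material
2 | ethynylmagnesium bromide | C#C[Mg]Br | starting material
3 | 1-(2,6-dimethoxyphenyl)prop-2-yn-1-ol (racemic) | COc1cccc(OC)c1C(O)C#C | intermediate
4 | 3-bromo-1-(2,6-dimethoxyphenyl)prop-2-yn-1-ol (racemic) | COc1cccc(OC)c1C(O)C#CBr | intermediate
5 | 1,4-bis(trimethylsilyl)buta-1,3-diyne | C[Si](C)(C)C#CC#C[Si](C)(C)C | starting material
6 | lithium 4-(trimethylsilyl)buta-1,3-diyn-1-ide | [Li]C#CC#C[Si](C)(C)C | intermediate (not isolated)
7 | 1-(2,6-dimethoxyphenyl)-5-(trimethylsilyl)penta-2,4-diyn-1-ol (racemic) | COc1cccc(OC)c1C(O)C#CC#C[Si](C)(C)C | intermediate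
8 | 1-(2,6-dimethoxyphenyl)penta-2,4-diyn-1-ol (racemic) | COc1cccc(OC)c1C(O)C#CC#C | intermediate
9 | 1,8-bis(2,6-dimethoxyphenyl)octa-2,4,6-triyne-1,8-diol (meso and racemic diastereomers, mixture) | COc1cccc(OC)c1C(O)C#CC#CC#CC(O)c1c(OC)cccc1OC | intermediate
10 | 1,8-bis(2,6-dimethoxyphenyl)octa-2,4,6-triyne-1,8-dione | COc1cccc(OC)c1C(=O)C#CC#CC#CC(=O)c1c(OC)cccc1OC | intermediate
11 | 3-methoxyprop-1-yne | COCC#C | starting material
12 | lithium 3-methoxyprop-1-yn-1-ide | [Li]C#CCOC | intermediate (not isolated)
13 | methyl 4-methoxybut-2-ynoate | COCC#CC(=O)OC | intermediate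
14 | lithium [(E)-1,4-dimethoxy-3-methyl-1-oxobut-2-en-2-yl](methyl)cuprate (Cu cis to the new methyl group) | [Li+].COC/C(C)=C(/[Cu-]C)C(=O)OC | intermediate (not isolated)
15 | methyl (Z)-4-methoxy-3-methylbut-2-enoate | COC/C(C)=C\C(=O)OC | intermediate
16 | lithium (1E,3E)-1,4-dimethoxy-3-methylbuta-1,3-dien-1-olate (OLi cis to C3, same geometry as 17) | CO/C=C(\C)/C=C(/OC)O[Li] | intermediate (not isolated)
17 | (1Z,3E)-1,4-dimethoxy-3-methyl-1-(trimethylsilyloxy)buta-1,3-diene | CO/C=C(\C)/C=C(/OC)O[Si](C)(C)C | intermediate
18 | 1,2-bis[2-(2,6-dimethoxybenzoyl)-3,6-dimethoxy-5-methyl-3-(trimethylsilyloxy)cyclohexa-1,4-dien-1-yl]ethyne (mixture of diastereomers) | COc1cccc(OC)c1C(=O)C1=C(C#CC2=C(C(=O)c3c(OC)cccc3OC)C(OC)(O[Si](C)(C)C)C=C(C)C2OC)C(OC)C(C)=CC1(OC)O[Si](C)(C)C | intermediate (not isolated)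
19 | 1,2-bis[2-(2,6-dimethoxybenzoyl)-6-methoxy-5-methyl-3-(trimethylsilyloxy)phenyl]ethyne | COc1cccc(OC)c1C(=O)c1c(O[Si](C)(C)C)cc(C)c(OC)c1C#Cc1c(OC)c(C)cc(O[Si](C)(C)C)c1C(=O)c1c(OC)cccc1OC | intermediate (not isolated)
20 | 1,2-bis[2-(2,6-dimethoxybenzoyl)-3-hydroxy-6-methoxy-5-methylphenyl]ethyne | COc1cccc(OC)c1C(=O)c1c(O)cc(C)c(OC)c1C#Cc1c(OC)c(C)cc(O)c1C(=O)c1c(OC)cccc1OC | intermediate
21 | acredinone A, 2-[2-(2,6-dimethoxybenzoyl)-3-hydroxy-6-methoxy-5-methylphenyl]-3-(2,6-dimethoxyphenyl)-4-hydroxy-7-methoxy-6-methyl-1H-inden-1-one | COc1cccc(OC)c1C(=O)c1c(O)cc(C)c(OC)c1C1=C(c2c(OC)cccc2OC)c2c(O)cc(C)c(OC)c2C1=O | target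

## Step count and risks

Total step count: 11 steps.
Longest linear sequence: 6 steps (steps 3, 4, 5, 6, 10, 11 from 5; equally steps 1, 2, 5, 6, 10, 11 from 1).

Steps most likely to fail:

1. Step 10 (double cycloaddition). Several processes could divert it. The diene may add at the inner triple bond or in a 1,6-sense without ring closure, giving open-chain vinylogous Michael adducts. The electron-poor triyne may oligomerise. The second annulation may stall because of crowding next to the 2,6-dimethoxybenzoyl group. The acetal may expel silanol instead of methanol, leaving methyl ethers in place of the phenols. The fallback uses known chemistry, sets out from 4 (with 17) and returns at 20. Oxidation of 4 with MnO2 in CH2Cl2 should give 3-bromo-1-(2,6-dimethoxyphenyl)prop-2-yn-1-one F1. A single Diels–Alder addition of 17 to this one acetylenic ketone, the established reaction class, should give [2-bromo-3,6-dimethoxy-4-methyl-6-(trimethylsilyloxy)cyclohexa-1,4-dien-1-yl](2,6-dimethoxyphenyl)methanone F2. Dilute HCl should convert this into (2-bromo-6-hydroxy-3-methoxy-4-methylphenyl)(2,6-dimethoxyphenyl)methanone F3. Two molecules of F3 are then joined through a two-carbon unit by double Stille coupling with bis(tributylstannyl)ethyne (Pd(PPh3)4, toluene, 100 °C) to give 20, and step 11 follows unchanged.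

2. Step 11 (carbonyl–alkyne metathesis). The ketone oxygen may attack the distal alkyne carbon and rest as a persistent 2-benzopyrylium ion. The superacid may cleave the 2,6-dimethoxybenzoyl groups by ipso-protonation. An ortho methoxy oxygen may cyclise onto the activated alkyne with demethylation. The fallback sets out from 20 and returns at 21 in two stages. Catalytic hydration of the alkyne (Ph3PAuCl/AgOTf, wet 1,4-dioxane, 60 °C) should give 1,2-bis[2-(2,6-dimethoxybenzoyl)-3-hydroxy-6-methoxy-5-methylphenyl]ethan-1-one F4; because 20 is symmetric, either direction of water addition gives this one ketone. Intramolecular aldol condensation (p-TsOH, toluene, reflux with water removal) then lets the methylene close onto the aroyl carbonyl of the ring that carries the new ketone. This is the only closure that gives a five-membered ring, and it delivers 21.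

3. Step 5 (Cadiot–Chodkiewicz coupling). Homocoupling of bromoalkyne 4, oxidative dimerisation of diyne 8, or decay of the terminal diyne under the basic copper conditions would give diyne and tetrayne diols that are hard to separate from 9. The fallback sets out from 8 and returns at 9, and it makes steps 1 and 2 unnecessary. Diyne 8 is coupled under the same copper/amine conditions with the simple partner (bromoethynyl)trimethylsilane, used in excess, to give 1-(2,6-dimethoxyphenyl)-7-(trimethylsilyl)hepta-2,4,6-triyn-1-ol F5. MeLi·LiBr (2 equiv, THF, −78 °C to rt) then deprotonates the carbinol and cleaves the C–Si bond to give lithium 7-(2,6-dimethoxyphenyl)-7-(lithiooxy)hepta-1,3,5-triyn-1-ide F6. This adds to aldehyde 1 (−78 °C, then aq. NH4Cl) to give 9, so the last bond is made by carbonyl addition of a triynyl anion and not by cross-coupling of two carbinol fragments.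

## Further compounds

F1 | step 10 | 3-bromo-1-(2,6-dimethoxyphenyl)prop-2-yn-1-one | COc1cccc(OC)c1C(=O)C#CBr
F2 | step 10 | [2-bromo-3,6-dimethoxy-4-methyl-6-(trimethylsilyloxy)cyclohexa-1,4-dien-1-yl](2,6-dimethoxyphenyl)methanone (mixture of diastereomers) | COc1cccc(OC)c1C(=O)C1=C(Br)C(OC)C(C)=CC1(OC)O[Si](C)(C)C
F3 | step 10 | (2-bromo-6-hydroxy-3-methoxy-4-methylphenyl)(2,6-dimethoxyphenyl)methanone | COc1cccc(OC)c1C(=O)c1c(O)cc(C)c(OC)c1Br
F4 | step 11 | 1,2-bis[2-(2,6-dimethoxybenzoyl)-3-hydroxy-6-methoxy-5-methylphenyl]ethan-1-one | COc1cccc(OC)c1C(=O)c1c(O)cc(C)c(OC)c1CC(=O)c1c(OC)c(C)cc(O)c1C(=O)c1c(OC)cccc1OC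
F5 | step 5 | 1-(2,6-dimethoxyphenyl)-7-(trimethylsilyl)hepta-2,4,6-triyn-1-ol (racemic) | COc1cccc(OC)c1C(O)C#CC#CC#C[Si](C)(C)C
F6 | step 5 | lithium 7-(2,6-dimethoxyphenyl)-7-(lithiooxy)hepta-1,3,5-triyn-1-ide | [Li]C#CC#CC#CC(O[Li])c1c(OC)cccc1OC
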